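Assumptions, one line each:
- Chamigrane numbering is used throughout. Ring A is C1–C6, with C6 the spiro carbon, C2 bearing Cl and C3 bearing CH3/Br. Ring B is C6–C11, with C7=C14H2, C9–OAc, C10–Br and C11 = CMe2.
- The SMILES decodes to (2S,3S,6R,9S,10R), with Br/Cl trans on ring A and OAc/Br cis on ring B.
- 4-Iodo-2-methylbut-1-ene is treated as purchasable (otherwise one Appel step from isoprenol).
- The roughly 87–90% ee expected from step 4 is raised to >99% by one recrystallisation of crystalline bromo-enone 10.

## Retrosynthetic overview
1. The acetate and C9 carbinol come from hydride reduction of α-bromo-β,γ-enone 15, which comes from kinetic deconjugation of α'-bromo-enone 13.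
2. The ring-A Br/Cl pair comes from the C2=C3 alkene of 10 via the epoxide: Cl at C2 by SN2, then Br at C3 by Cl-assisted SN1. Direct BrCl addition would place Cl at the tertiary carbon.
3. Compound 10 comes from spiro-enone 9 by α'-bromination, and 9 comes from vinylogous ester 8 by MeLi addition (Stork–Danheiser transposition).
4. Ring A is closed by RCM of 7. The C6 quaternary centre is set by Pd-catalysed decarboxylative asymmetric allylic alkylation of enol carbonate 6.
5. Ring order: ring B is bought as dimedone, and ring A is formed second by RCM.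

## Route

**Step 1**
Reactants: 1 dimedone
Product: 2, 3-isobutoxy-5,5-dimethylcyclohex-2-en-1-one
Conditions: i-BuOH, cat. TsOH, toluene, Dean–Stark reflux
Reagents that add atoms: isobutanol, CC(C)CO
Why: Acid-catalysed vinylogous esterification masks one carbonyl and leaves C6 (α') as the only kinetic enolisation site; no stereocentre is formed.

**Step 2**
Reactants: 2; 3 4-iodo-2-methylbut-1-ene
Product: 4, (±)-3-isobutoxy-5,5-dimethyl-6-(3-methylbut-3-enyl)cyclohex-2-en-1-one
Conditions: LDA, THF, −78 °C; then 3, −78 → 23 °C
Reagents that add atoms: 3, C=C(C)CCI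
Why: Stork–Danheiser kinetic α'-enolate alkylation with a primary iodide; the racemic C6 centre is erased in step 3.

**Step 3**
Reactants: 4; 5 allyl chloroformate
Product: 6, allyl dienyl carbonate (O-acylated C6=C7 enol of 4)
Conditions: LDA, TMEDA, THF, −78 °C; then 5
Reagents that add atoms: 5, C=CCOC(=O)Cl
Why: The tetrasubstituted lithium enolate undergoes O-acylation with the chloroformate because C-attack at the neopentyl C6 is blocked, and C6 becomes sp2.

**Step 4**
Reactants: 6
Product: 7, (S)-6-allyl-3-isobutoxy-5,5-dimethyl-6-(3-methylbut-3-enyl)cyclohex-2-en-1-one (+ CO2)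
Conditions: Pd(dmdba)2 (10 mol %), (R)-(CF3)3-t-BuPHOX (12 mol %), toluene, 10–25 °C
Reagents that add atoms: none
Why: Decarboxylative asymmetric allylic alkylation (Tsuji–Trost type) sets C6 by ligand-controlled enolate-face selection; the (R)-ligand is assigned by analogy with (S)-ligand → (S)-2-allyl-2-methylcyclohexanone, is to be confirmed by the rotation of 9, and the antipodal ligand is equally available.

**Step 5**
Reactants: 7
Product: 8, (6S)-3-isobutoxy-5,5,9-trimethylspiro[5.5]undeca-2,8-dien-1-one (+ ethylene)
Conditions: Grubbs II (5 mol %), CH2Cl2, 40 °C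
Reagents that add atoms: none
Why: Ring-closing metathesis of the monosubstituted and 1,1-disubstituted alkenes closes ring A as the C2=C3 trisubstituted alkene and leaves C6 untouched.

**Step 6**
Reactants: 8
Product: 9, (6S)-chamigra-2,7-dien-9-one (1,5,5,9-tetramethylspiro[5.5]undeca-1,8-dien-3-one)
Conditions: MeLi, CeCl3, THF, −78 → 0 °C; then 10% aq HCl, 23 °C
Reagents that add atoms: methyllithium, [Li]C; water, O
Why: Organocerium 1,2-addition to the hindered C7 carbonyl followed by Stork–Danheiser hydrolysis and transposition gives the C7(CH3)=C8–C9=O enone; no new stereocentre is formed.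

**Step 7**
Reactants: 9
Product: 10, (6R,10R)-10-bromochamigra-2,7-dien-9-one
Conditions: i) LDA, TMSCl, THF, −78 °C; ii) NBS, NaHCO3, THF, −78 → 0 °C on the crude enol silane; recrystallise
Reagents that add atoms: N-bromosuccinimide, O=C1CCC(=O)N1Br
Why: Kinetic α'-deprotonation (as for isophorone) gives the cross-conjugated silyl dienol ether, which outcompetes the ring-A alkene for Br+; the epimerisable C10 settles as the pseudo-equatorial bromide cis to C1, because ring B prefers the half-chair that holds C14 over the flat C1–C2=C3 side of ring A.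

**Step 8**
Reactants: 10
Product: 11, (2R,3S,6R,10R)-10-bromo-2,3-epoxychamigr-7-en-9-one
Conditions: mCPBA, NaHCO3, CH2Cl2, 0 °C
Reagents that add atoms: mCPBA, O=C(OO)c1cccc(Cl)c1
Why: Prilezhaev epoxidation occurs only at the electron-rich trisubstituted alkene and from the ring-A face anti to C7, since CMe2 is equatorial on ring A and C7 with its C14 methyl is pseudo-axial and shields the other face.

**Step 9**
Reactants: 11
Product: 12, (2S,3S,6R,10R)-10-bromo-2-chloro-3-hydroxychamigr-7-en-9-one
Conditions: LiCl (5 equiv), AcOH (3 equiv), THF, 23 → 40 °C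
Reagents that add atoms: lithium chloride, [Li+].[Cl-]
Why: Nucleophilic, weakly acidic trans-diaxial (Fürst–Plattner) SN2 opening at the secondary C2 with inversion, as in 5α,6α-epoxy steroids → 6β-chloro-5α-ols, sets C2 and leaves the tertiary C3–OH anti-periplanar to Cl.

**Step 10**
Reactants: 12
Product: 13, (2S,3S,6R,10R)-3,10-dibromo-2-chlorochamigr-7-en-9-one
Conditions: TMSBr (3 equiv), CH2Cl2, −20 → 0 °C
Reagents that add atoms: bromotrimethylsilane, C[Si](C)(C)Br
Why: SN1 with anchimeric assistance: loss of the activated C3–O anti to C2–Cl gives a chlorine-bridged tertiary cation that bromide opens at C3 from the face opposite Cl (Markovnikov and diaxial), giving net retention; any E1 alkene re-adds HBr through the same cation, and the bromo-enone has no acid-labile group.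

**Step 11**
Reactants: 13
Product: 14, (2S,3S,6R,10R)-3,10-dibromo-9-(tert-butyldimethylsilyloxy)-2-chlorochamigra-7(14),8-diene
Conditions: TBSOTf, Et3N, CH2Cl2, −20 → 0 °C
Reagents that add atoms: TBSOTf, CC(C)(C)[Si](C)(C)OS(=O)(=O)C(F)(F)F
Why: Soft enolisation: Et3N removes an exposed C14–H from the O-silylated enone rather than the C10–H buried between Br, CMe2 and ring A, giving the extended dienol ether; the β-chloro group retards ionisation of the tertiary bromide, and no stereocentre changes.

**Step 12**
Reactants: 14
Product: 15, (2S,3S,6R,10R)-3,10-dibromo-2-chlorochamigr-7(14)-en-9-one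
Conditions: TBAF/AcOH (1:1.5), THF, −78 °C; cold NaHCO3 work-up; used crude
Reagents that add atoms: none
Why: Fluoride releases the extended dienolate, and buffered kinetic protonation at the α-carbon C8 (Ringold-type deconjugation) gives the exocyclic methylene; the low temperature and buffering suppress E2, Favorskii reaction and C10 epimerisation.

**Step 13**
Reactants: 15
Product: 16, isoobtusol, (2S,3S,6R,9S,10R)-3,10-dibromo-2-chlorochamigr-7(14)-en-9-ol
Conditions: DIBAL-H, Et2O, −78 °C
Reagents that add atoms: none
Why: In this diastereoselective 1,2-reduction, hydride adds to the carbonyl face opposite the C10 bromine while the axial C11 methyl blocks the alternative trajectory, giving the cis-bromohydrin (9S); a cis-bromohydrin cannot close to an epoxide.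

**Step 14**
Reactants: 16
Product: 17, 9-acetylisoobtusol (target)
Conditions: Ac2O, pyridine, cat. DMAP, CH2Cl2, 0 → 23 °C
Reagents that add atoms: acetic anhydride, CC(=O)OC(C)=O
Why: DMAP-catalysed O-acylation of the only hydroxyl proceeds with retention at C9 under conditions too mild to eliminate the deactivated tertiary bromide.

## Compound list
1 | dimedone | CC1(C)CC(=O)CC(=O)C1 | starting material
2 | 3-isobutoxy-5,5-dimethylcyclohex-2-enone | CC(C)COC1=CC(=O)CC(C)(C)C1 | intermediate
3 | 4-iodo-2-methylbut-1-ene | C=C(C)CCI | starting material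
4 | (±)-6-(3-methylbut-3-enyl) vinylogous ester | CC(C)COC1=CC(=O)C(CCC(C)=C)C(C)(C)C1 | intermediate
5 | allyl chloroformate | C=CCOC(=O)Cl | starting material
6 | allyl dienyl (enol) carbonate | C=CCOC(=O)OC1=C(CCC(C)=C)C(C)(C)CC(OCC(C)C)=C1 | intermediate
7 | (S)-α-quaternary allyl ketone | O=C1C=C(OCC(C)C)CC(C)(C)[C@@]1(CC=C)CCC(C)=C | intermediate
8 | (6S)-spiro vinylogous ester | O=C1C=C(OCC(C)C)CC(C)(C)[C@@]12CCC(C)=CC2 | intermediate
9 | (6S)-chamigra-2,7-dien-9-one | CC1=CC(=O)CC(C)(C)[C@@]12CCC(C)=CC2 | intermediate
10 | (6R,10R)-10-bromochamigra-2,7-dien-9-one | CC1=CC(=O)[C@H](Br)C(C)(C)[C@@]12CCC(C)=CC2 | intermediate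
11 | (2R,3S,6R,10R)-2,3-epoxide | CC1=CC(=O)[C@H](Br)C(C)(C)[C@@]12CC[C@]3(C)O[C@@H]3C2 | intermediate
12 | (2S,3S,6R,10R)-2-chloro-3-ol | CC1=CC(=O)[C@H](Br)C(C)(C)[C@@]12CC[C@](C)(O)[C@@H](Cl)C2 | intermediate
13 | (2S,3S,6R,10R)-3,10-dibromo-2-chloro enone | CC1=CC(=O)[C@H](Br)C(C)(C)[C@@]12CC[C@](C)(Br)[C@@H](Cl)C2 | intermediate
14 | extended TBS dienol ether | C=C1C=C(O[Si](C)(C)C(C)(C)C)[C@H](Br)C(C)(C)[C@@]12CC[C@](C)(Br)[C@@H](Cl)C2 | intermediate
15 | α-bromo-β,γ-enone (exocyclic methylene) | C=C1CC(=O)[C@H](Br)C(C)(C)[C@@]12CC[C@](C)(Br)[C@@H](Cl)C2 | intermediate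
16 | isoobtusol | C=C1C[C@H](O)[C@H](Br)C(C)(C)[C@@]12CC[C@](C)(Br)[C@@H](Cl)C2 | intermediate
17 | 9-acetylisoobtusol | C=C1C[C@H](OC(C)=O)[C@H](Br)C(C)(C)[C@@]12CC[C@](C)(Br)[C@@H](Cl)C2 | target

## Step count
Total steps: 14. Longest linear sequence: 14. Steps 11–13 can be telescoped.

## Steps most likely to fail
1. **Step 9.**
   - Risk: chloride must reach C2 on the congested face syn to the pseudo-axial C7/C14, so the epoxide may be inert or may open at C3.
   - Fallback: bring the chlorine in with the allyl unit. Use a 2-chloroallyl enol carbonate in steps 3–4 and RCM to the tetrasubstituted C2(Cl)=C3(CH3) alkene. Then set C2 and C3 at the acid-stable bromo-enone stage by adding H–Br from the open face, through C2 protonation, a Cl-bridged C3 cation and bromide capture, so that nothing has to approach the hindered face.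
2. **Step 10.**
   - Risk: the tertiary OH → Br exchange may give E1 products or the C3 epimer, and HBr may epimerise C10.
   - Fallback: reverse the halogen order so that C3–Br is made stereospecifically. Prepare the diastereomeric (2S,3R)-epoxide under reagent control (Shi epoxidation) and open it at the tertiary carbon with MgBr2 or TMSBr with inversion. Then replace the anti C2–OH by Cl with retention through the bromonium ion (SOCl2, internal return).
3. **Steps 11–12.**
   - Risk: in deconjugating an α'-bromo-enone, enolisation toward C10, reconjugation or Favorskii contraction may win.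
   - Fallback: abandon the enone and form ring B last by a Me2AlCl-promoted type-II carbonyl-ene cyclisation. The substrate is a ring-A intermediate whose C6 carries an isopropenyl group and a CMe2–CHBr–CHO chain. This creates the C8–C9 bond, the C9 carbinol and the C7=CH2 group in one event, and it cannot give a conjugated isomer.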